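**Plan**
- Retrosynthesis first removes the six C–Br bonds (C2, C3 and C6 of each ring) together with both aromatic sextets, giving an alicyclic bis(cyclohexane-1,2-dione). The four C=O groups are then traced back to two ring epoxides, and the C7–C7' bridge is cut last, as C7=C7', into two vinyl groups.
- The feature that allows this: each ring is a 1-alkyl-2,3,6-tribromo-4,5-dihydroxybenzene, the fully brominated aromatic tautomer of a 4-alkylcyclohexane-1,2-dione. C4 and C5 are the carbonyl carbons, C1 is the alkyl-bearing CH, and C2, C3 and C6 are the three CH2 groups.
- Forward: both six-membered carbocycles come ready-made in 4-vinylcyclohexene, one per half. Ring epoxidation, vinyl homometathesis (joins the halves at C7=C7'), hydrogenation, epoxide hydrolysis and diol oxidation give the bis-dione; no ring is closed anywhere.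
- Excess bromine then aromatizes and perbrominates both rings in one operation.
- Stereochemistry: the target has no stereocentre. The sp3 centres and the alkene geometry of the intermediates are left uncontrolled and are all erased by hydrogenation and aromatization.

Key step: step 6

Assumption: the target is achiral, so the request for a single enantiomer is met trivially. Compounds 2–6 and 8 are carried as racemic diastereomer mixtures that all converge; their SMILES show one representative isomer.

**Step 1**
Reactants: 1 4-vinylcyclohexene (racemic)
Product: 2 3-vinyl-7-oxabicyclo[4.1.0]heptane (1,2-epoxy-4-vinylcyclohexane; cis/trans mixture)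
Conditions: mCPBA (1.0 equiv), CH2Cl2, 0 °C
Reagents that add atoms: mCPBA, O=C(OO)c1cccc(Cl)c1
Why: Prilezhaev epoxidation, in which the peracid should attack the electron-richer cis-disubstituted ring alkene much faster than the monosubstituted vinyl group; the cis-fused oxirane forms on either ring face, which does not matter because every sp3 centre is erased later.

**Step 2**
Reactants: 2 3-vinyl-7-oxabicyclo[4.1.0]heptane (two molecules)
Product: 3 1,2-bis(7-oxabicyclo[4.1.0]heptan-3-yl)ethene (E/Z mixture; E drawn)
Conditions: Grubbs II (2 mol%), CH2Cl2, 40 °C, Ar sparge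
Reagents that add atoms: none
Why: Ruthenium-catalysed olefin homometathesis of a terminal alkene, driven by loss of ethylene; the dialkyl oxirane is inert to the Ru carbene, no ring alkene remains to compete, and the alkene geometry is irrelevant because the double bond is hydrogenated next.

**Step 3**
Reactants: 3 1,2-bis(7-oxabicyclo[4.1.0]heptan-3-yl)ethene
Product: 4 1,2-bis(7-oxabicyclo[4.1.0]heptan-3-yl)ethane
Conditions: H2 (1 atm), 5% Pd/C, EtOAc, rt
Reagents that add atoms: none
Why: Heterogeneous catalytic hydrogenation of an unhindered 1,2-disubstituted alkene; the oxiranes are neither allylic nor benzylic and should not be hydrogenolysed over Pd/C in neutral ethyl acetate at 1 atm.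

**Step 4**
Reactants: 4 1,2-bis(7-oxabicyclo[4.1.0]heptan-3-yl)ethane
Product: 5 4,4'-(ethane-1,2-diyl)bis(cyclohexane-1,2-diol) (both diols trans)
Conditions: HClO4 (cat.), THF/H2O, rt to 40 °C
Reagents that add atoms: water, O
Why: Acid-catalysed epoxide hydrolysis, in which water opens the protonated oxirane with inversion (anti, trans-diaxial, Fürst–Plattner), so each ring becomes a trans-1,2-diol; the carbinol configurations set by this anti opening are of no consequence because both carbons become C=O in step 5.

**Step 5**
Reactants: 5 4,4'-(ethane-1,2-diyl)bis(cyclohexane-1,2-diol)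
Product: 6 4,4'-(ethane-1,2-diyl)bis(cyclohexane-1,2-dione) (largely as its diosphenol tautomer)
Conditions: IBX (6 equiv), DMSO, rt
Reagents that add atoms: none
Why: IBX oxidation of vicinal diols, which in DMSO is known to stop at the α-diketone without glycol C–C cleavage; the four secondary alcohols should be oxidized in turn while the two remaining CH centres stay untouched.

**Step 6**
Reactants: 6 4,4'-(ethane-1,2-diyl)bis(cyclohexane-1,2-dione); 7 bromine
Product: 10 1,2-bis(2,3,6-tribromo-4,5-dihydroxyphenyl)ethane (target), via bis(α-bromodiosphenol) 8 (not isolated), via bis(3-bromocatechol) 9 (not isolated)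
Conditions: Br2 (8.5 equiv), AcOH, dark, 15 °C → 60 °C; aq. Na2S2O4 wash, crystallization
Reagents that add atoms: bromine (7), BrBr
Why: Each ring reacts through its diosphenol enol: Br2 brominates an enol (α) carbon to give 8, a second α-bromination followed by dehydrobromination (1,2- or vinylogous 1,4-loss of HBr) and keto–enol tautomerization raises the ring to the bromocatechol 9, and two electrophilic aromatic substitutions ortho and para to the hydroxyls fill the last CH positions. The closest known reaction type is the halogenative aromatization (bromination–dehydrobromination) of cyclohexane-1,2-diones and cyclohexanones to bromocatechols and bromophenols, combined with the exhaustive ring bromination of catechols. No ring is closed, since only the two existing carbocycles are aromatized, and no stereocentre is formed, the two CH centres of 6 becoming sp2. Regiochemistry cannot go astray because C2, C3 and C6 are the only ring positions able to accept bromine: C3 and C6 are the α-carbons of the dione and C2 lies para to the C5 hydroxyl once the ring is aromatic. What must be controlled is the competition between ring and benzylic (C7–H) bromination; a polar, non-radical medium (acetic acid, no light, no initiator) should decide it for the ring, since electrophilic attack on an enol or a catechol is orders of magnitude faster than hydrogen abstraction from the bridge methylenes when no bromine atoms are generated. The HBr released catalyses enolization and holds the catechol/o-quinone couple on the reduced side, and the dithionite wash returns any quinone formed by the slight excess of bromine.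

**Compound list**
1 | 4-vinylcyclohexene (racemic butadiene dimer) | C=CC1CCC=CC1 | starting material
2 | 3-vinyl-7-oxabicyclo[4.1.0]heptane (cis/trans mixture, racemic; one isomer drawn) | C=C[C@H]1CC[C@@H]2O[C@@H]2C1 | intermediate
3 | 1,2-bis(7-oxabicyclo[4.1.0]heptan-3-yl)ethene (E/Z and diastereomer mixture; E isomer drawn) | C1[C@@H]2O[C@@H]2CC[C@H]1/C=C/[C@H]1CC[C@@H]2O[C@@H]2C1 | intermediate
4 | 1,2-bis(7-oxabicyclo[4.1.0]heptan-3-yl)ethane (diastereomer mixture; one drawn) | C1[C@@H]2O[C@@H]2CC[C@H]1CC[C@H]1CC[C@@H]2O[C@@H]2C1 | intermediate
5 | 4,4'-(ethane-1,2-diyl)bis(cyclohexane-1,2-diol), both diols trans (diastereomer mixture; one drawn) | O[C@@H]1CC[C@@H](CC[C@H]2CC[C@@H](O)[C@H](O)C2)C[C@H]1O | intermediate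
6 | 4,4'-(ethane-1,2-diyl)bis(cyclohexane-1,2-dione) (meso/rac mixture; one drawn; diketone form written) | O=C1CC[C@@H](CC[C@H]2CCC(=O)C(=O)C2)CC1=O | intermediate
7 | bromine | BrBr | starting material
8 | 5,5'-(ethane-1,2-diyl)bis(3-bromo-2-hydroxycyclohex-2-en-1-one) (one regioisomer drawn; bromination at the other α-carbon converges) | OC1=C(Br)C[C@@H](CC[C@H]2CC(Br)=C(O)C(=O)C2)CC1=O | intermediate
9 | 5,5'-(ethane-1,2-diyl)bis(3-bromobenzene-1,2-diol) (one regioisomer drawn; the isomer converges) | Oc1cc(CCc2cc(O)c(O)c(Br)c2)cc(Br)c1O | intermediate
10 | 1,2-bis(2,3,6-tribromo-4,5-dihydroxyphenyl)ethane (achiral) | Oc1c(O)c(Br)c(CCc2c(Br)c(O)c(O)c(Br)c2Br)c(Br)c1Br | target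

**Step count and risks**
Total step count: 6. Longest linear sequence: 6 (the route is fully linear from 1).

Steps most likely to fail:

1. Step 6. The cascade may stall at polybrominated, non-aromatic diones if HBr loss is slow, or surplus bromine may carry the catechols on to o-quinones or start radical bromination at the bridge, so that aromatization and halogenation interfere with each other. Fallback: separate the two events. From 6, iodine-catalysed dehydrogenative aromatization (I2 cat., DMSO, 100 °C, DMSO as terminal oxidant) should give 4,4'-(ethane-1,2-diyl)di(benzene-1,2-diol) F1. Exhaustive electrophilic bromination of this isolated bis-catechol (Br2, 6.5 equiv, AcOH, dark, rt) then returns to the route at 10.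

2. Step 5. The fourfold oxidation of a polar tetraol may stop at the ketol stage, run past the dione oxidation level, or cleave the glycol C–C bond. Fallback: avoid the tetraol. From 4, a Kornblum-type oxidative opening of both oxiranes by DMSO (BF3·OEt2 cat., 90 °C) should give 4,4'-(ethane-1,2-diyl)bis(2-hydroxycyclohexan-1-one) F2 as a regioisomer mixture. Copper(II) oxidation of the acyloins (Cu(OAc)2, aq. AcOH, reflux) then converges on 6, so steps 4 and 5 are bypassed.

3. Step 2. Dimerization of an α-branched terminal olefin may turn over slowly, allowing the catalyst to decay to ruthenium hydrides that move the double bond out of the terminal position. Fallback: make the C7=C7' bond by reductive carbonyl coupling instead.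
   - From 2, acid hydrolysis (HClO4 cat., THF/H2O) gives trans-4-vinylcyclohexane-1,2-diol F3.
   - Benzylation (NaH, BnBr, DMF) gives trans-1,2-bis(benzyloxy)-4-vinylcyclohexane F4.
   - Lemieux–Johnson cleavage of the vinyl group (OsO4 cat., NaIO4, 2,6-lutidine, dioxane/H2O) gives trans-3,4-bis(benzyloxy)cyclohexane-1-carbaldehyde F5.
   - McMurry coupling (TiCl4, Zn, THF, reflux) gives 1,2-bis[trans-3,4-bis(benzyloxy)cyclohexyl]ethene F6.
   - One hydrogenation (H2, Pd/C, EtOH/EtOAc) saturates the alkene and removes the four benzyl ethers, returning to the route at 5.

**Further compounds**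
F1 | step 6 | 4,4'-(ethane-1,2-diyl)di(benzene-1,2-diol) | Oc1ccc(CCc2ccc(O)c(O)c2)cc1O
F2 | step 5 | 4,4'-(ethane-1,2-diyl)bis(2-hydroxycyclohexan-1-one) (regio- and diastereomer mixture; one drawn) | O=C1CC[C@@H](CC[C@H]2CCC(=O)[C@@H](O)C2)C[C@H]1O
F3 | step 2 | trans-4-vinylcyclohexane-1,2-diol (C4 epimer mixture; one drawn) | C=C[C@H]1CC[C@@H](O)[C@H](O)C1
F4 | step 2 | trans-1,2-bis(benzyloxy)-4-vinylcyclohexane (one isomer drawn) | C=C[C@H]1CC[C@@H](OCc2ccccc2)[C@H](OCc2ccccc2)C1
F5 | step 2 | trans-3,4-bis(benzyloxy)cyclohexane-1-carbaldehyde (one isomer drawn) | O=C[C@H]1CC[C@@H](OCc2ccccc2)[C@H](OCc2ccccc2)C1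
F6 | step 2 | 1,2-bis[trans-3,4-bis(benzyloxy)cyclohexyl]ethene (E isomer, one diastereomer drawn) | C1[C@H](OCc2ccccc2)[C@@H](OCc2ccccc2)CC[C@H]1/C=C/[C@H]1CC[C@@H](OCc2ccccc2)[C@H](OCc2ccccc2)C1
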